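The early excess of left-handed product over right-handed product in the flask rests on one ratio, the selectivity factor s: the log loss of left-handed substrate, −ln(c left-handed substrate / its charge), divided by the same loss of right-handed substrate. Later, with s held, the excess also shifts with conversion.

| setting | elm | larch | flask |
|---|---|---|---|
| left-handed substrate | 0.050 M | 0.050 M | 0.050 M |
| right-handed substrate | 0.050 M | 0.050 M | 0.050 M |
| gas | 4.5 mM (held) | 4.5 mM (held) | 4.5 mM (held) |
| precatalyst | 3.5 mM | 5.5 mM | 2.5 mM |
| remark | run made earlier | run made earlier |  |
| time |  |  | 50 min |
- elm (time / min: left-handed substrate / %, right-handed substrate / %, left-handed product / %): 5.00: 50.1, 49.3, 0; 10.0: 48.3, 49.5, 1.3; 15.0: 47.3, 48.6, 2.9; 20.0: 44.2, 48.2, 5.2; 25.0: 43.6, 47.3, 7.2; 30.0: 40.6, 47.2, 7.5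
- larch (time / min: left-handed substrate / %, right-handed substrate / %, left-handed product / %): 5.00: 49.4, 49.8, 0; 10.0: 47.4, 48.9, 1.0; 15.0: 46.3, 48.4, 3.8; 20.0: 43.3, 48.7, 5.2; 25.0: 41.3, 47.2, 7.7; 30.0: 39.3, 45.4, 9.7

(standard deviation of a reading: 0.5 percentage points)
- free catalyst is single-handed; left-handed substrate and right-handed substrate are mirror images of each other, charged as a racemate, each of them at the stated concentration
- at the start none of the gas is in solution
- an excess is the difference of the two amounts in percent of their sum
- an excess is below zero if the other one leads
- part of the left-handed substrate and right-handed substrate charged together that has reacted at 50 min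
- excess of left-handed product over right-handed product in the product at 50 min
- excess of right-handed substrate over left-handed substrate among what is left of the two at 50 min

Before I reckon s, I ask which numbers it needs, using the last readings of elm and larch at 30.0 min.

1. Lag and catalyst level: I assume both substrates meet the same catalyst on the same clock, each lost in proportion to itself. These then cancel in s.

2. Left-handed readings: one scatter on larch's last reading moves the pooled s by 2.82%.

3. Right-handed readings: the same scatter moves it by 7.11%, more than the left-handed shift. So the small loss is the number to know well.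

4. Precatalyst: elm by itself gives 3.61 and larch 2.50. But one scatter is worth 18.3% on elm's right-handed loss, so I read no trend and pool the runs.

5. Pooled, the ratio of the two log losses is 2.91: this is s. Early on, the product excess is s less one over s plus one, so I reckon 48.9%, and one right-handed scatter moves that by 2.7 percentage points.

The forecast says c 16%, eP 49%, eS 9%, and of the ratio: “Selectivity is about 3, though poorly determined.”

The flask gives c 18.0%, eP 52.0%, eS 11.1%, inside the forecast's margins.

    free catalyst + left-handed substrate ⇌ catalyst intermediate A (K = 19.0 M⁻¹, k = 250 M⁻¹ min⁻¹)
    free catalyst + right-handed substrate ⇌ catalyst intermediate B (K = 11.1 M⁻¹, k = 4470 M⁻¹ min⁻¹)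
    partner + catalyst intermediate A → free catalyst + left-handed product (k = 212 M⁻¹ min⁻¹)
    partner + catalyst intermediate B → free catalyst + right-handed product (k = 97.6 M⁻¹ min⁻¹)
    2 free catalyst ⇌ resting dimer (K = 12000 M⁻¹, k = 35.6 M⁻¹ min⁻¹)
    gas ⇌ partner, rate k6*(csat - [partner]) (kL = 0.349 min⁻¹)
    partner + precatalyst → free catalyst + spent reagent (k = 14.4 M⁻¹ min⁻¹)

In the flask, 73% of the left-handed charge and 91% of the right-handed charge stand unbound at 50.0 min, so s is 3.38. By the early rule that s gives 53.9%, and the flask's excess at 5.00 min is 54.9%. The neighbour flask, with 0.0043 M of precatalyst, leaves 66% and 88%, so its s is 3.39, against my reading of 2.91; its excess of 50.9% stands at c 22.8%, so it is no early figure. The flask's excess stands because catalyst intermediate B falls back to free catalyst and right-handed substrate: with that backward step taken away, the excess goes from 52.0% to −99.2%.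

The readings are calculated for an exercise; noise was put on by code.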